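The target is cut at the C3=C4 double bond of the 2H-pyran fused to ring B, the only alkene of that ring, which sits between aromatic carbon C4a and the gem-dimethyl carbon C2 bound to O1. Ring-closing metathesis of a vinyl group on C4a with a 1,1-dimethylallyl ether on the C8a oxygen makes this bond and the pyran ring in one operation, on a benzophenone that already carries the whole skeleton. The precursor is a fully assembled diaryl ketone with both remaining phenols as MOM ethers; the aldehyde that later becomes the styrene is first used to tell the two ring B phenols apart by hydrogen bonding.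

Key step: step 9

Remark: ring B is numbered as a chromene (O1, C2, C3, C4, C4a, C5 to C8, C8a) and ring A is the 2-hydroxy-4,6-dimethoxyphenyl ring; the target has no stereocentre, and carbinol 12 is carried as the racemate.

Step 1
Reactants: 1 5-bromobenzene-1,3-diol
Product: 3 2-bromo-4,6-dihydroxybenzaldehyde, via aryl iminium chloride 2 (not isolated)
Conditions: POCl3, DMF, MeCN, −15 °C to rt; then H2O, 50 °C
Reagents that add atoms: N,N-dimethylformamide, CN(C)C=O (formyl carbon); water, O (carbonyl oxygen)
Why: Vilsmeier–Haack formylation of a resorcinol goes para to one hydroxyl and ortho to the other rather than between the two hydroxyls, so the formyl group should enter next to bromine and, after hydrolysis of the iminium salt, give an aldehyde that hydrogen-bonds to only one of the two phenols.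

Step 2
Reactants: 3 2-bromo-4,6-dihydroxybenzaldehyde
Product: 4 2-bromo-6-hydroxy-4-(methoxymethoxy)benzaldehyde
Conditions: MOMCl (1.05 equiv), K2CO3, acetone, 0 °C to rt
Reagents that add atoms: chloromethyl methyl ether, COCCl
Why: In this Williamson etherification under weak base the 4-hydroxyl para to the formyl group is the more acidic and is free, whereas the 6-hydroxyl is chelated to the aldehyde, so one equivalent of MOMCl should protect the 4-position selectively, as is standard for 2,4-dihydroxybenzaldehydes.

Step 3
Reactants: 4 2-bromo-6-hydroxy-4-(methoxymethoxy)benzaldehyde; 5 3-chloro-3-methylbut-1-yne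
Product: 6 2-bromo-4-(methoxymethoxy)-6-[(2-methylbut-3-yn-2-yl)oxy]benzaldehyde
Conditions: DBU, CuCl2·2H2O (cat.), MeCN, 0 °C
Reagents that add atoms: none
Why: Copper-catalysed propargylic etherification of a phenoxide with a tertiary propargylic chloride is the standard entry to aryl 1,1-dimethylpropargyl ethers; DBU breaks the chelate, and the low temperature keeps the new ether from sigmatropic rearrangement.

Step 4
Reactants: 6 2-bromo-4-(methoxymethoxy)-6-[(2-methylbut-3-yn-2-yl)oxy]benzaldehyde
Product: 7 2-bromo-4-(methoxymethoxy)-6-[(2-methylbut-3-en-2-yl)oxy]benzaldehyde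
Conditions: H2 (1 atm), Pd/CaCO3 poisoned with Pb(OAc)2 (Lindlar catalyst), quinoline, EtOAc, rt
Reagents that add atoms: none
Why: Lindlar semihydrogenation of a terminal alkyne stops at the alkene, and with quinoline at one atmosphere of hydrogen the aryl bromide, the aldehyde and the acetal should be left alone; no styrene is present yet that could be over-reduced.

Step 5
Reactants: 7 2-bromo-4-(methoxymethoxy)-6-[(2-methylbut-3-en-2-yl)oxy]benzaldehyde
Product: 8 1-bromo-2-ethenyl-5-(methoxymethoxy)-3-[(2-methylbut-3-en-2-yl)oxy]benzene
Conditions: Ph3PCH3Br, KOtBu, THF, 0 °C to rt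
Reagents that add atoms: methyltriphenylphosphonium bromide, C[P+](c1ccccc1)(c1ccccc1)c1ccccc1.[Br-]
Why: Wittig methylenation with the unstabilised ylide works on 2,6-disubstituted, non-enolisable benzaldehydes, and the cold basic medium endangers neither the tertiary allyl ether nor the MOM group.

Step 6
Reactants: 9 2-hydroxy-4,6-dimethoxybenzaldehyde
Product: 10 2,4-dimethoxy-6-(methoxymethoxy)benzaldehyde
Conditions: NaH, MOMCl, DMF, 0 °C to rt
Reagents that add atoms: chloromethyl methyl ether, COCCl
Why: Williamson etherification of the sodium phenoxide masks the chelated phenol of ring A with the same acetal as on ring B, so that both can be removed together at the end without a late demethylation.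

Step 7
Reactants: 8 1-bromo-2-ethenyl-5-(methoxymethoxy)-3-[(2-methylbut-3-en-2-yl)oxy]benzene; 10 2,4-dimethoxy-6-(methoxymethoxy)benzaldehyde
Product: 12 racemic [2,4-dimethoxy-6-(methoxymethoxy)phenyl]{2-ethenyl-5-(methoxymethoxy)-3-[(2-methylbut-3-en-2-yl)oxy]phenyl}methanol, via aryllithium 11 (not isolated)
Conditions: n-BuLi (1.05 equiv), THF, −78 °C; then 10, −78 to −20 °C; H2O
Reagents that add atoms: none
Why: Bromine–lithium exchange at −78 °C is faster than addition of butyllithium to the styrene, and 1,2-addition of the aryllithium to the non-enolisable aldehyde should give the diarylcarbinol; its stereocentre forms without control and is erased by the oxidation in step 8, and the neutral quench protects the easily ionised benzhydrol.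

Step 8
Reactants: 12 racemic [2,4-dimethoxy-6-(methoxymethoxy)phenyl]{2-ethenyl-5-(methoxymethoxy)-3-[(2-methylbut-3-en-2-yl)oxy]phenyl}methanol
Product: 13 [2,4-dimethoxy-6-(methoxymethoxy)phenyl]{2-ethenyl-5-(methoxymethoxy)-3-[(2-methylbut-3-en-2-yl)oxy]phenyl}methanone
Conditions: Dess–Martin periodinane, NaHCO3, CH2Cl2, 0 °C to rt
Reagents that add atoms: none
Why: Dess–Martin oxidation converts hindered benzhydrols into diaryl ketones at room temperature without touching alkenes, and the hydrogencarbonate buffer keeps the acetic acid formed away from the acetals and the tertiary allyl ether.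

Step 9
Reactants: 13 [2,4-dimethoxy-6-(methoxymethoxy)phenyl]{2-ethenyl-5-(methoxymethoxy)-3-[(2-methylbut-3-en-2-yl)oxy]phenyl}methanone
Product: 14 [2,4-dimethoxy-6-(methoxymethoxy)phenyl][7-(methoxymethoxy)-2,2-dimethyl-2H-chromen-5-yl]methanone
Conditions: RuCl2(=CHPh)(PCy3)(H2IMes) (second-generation Grubbs catalyst, 5 mol %), degassed acid-free CH2Cl2 (0.005 M), 35–40 °C
Reagents that add atoms: none
Why: Olefin metathesis by the [2+2]/retro-[2+2] mechanism: the benzylidene of the catalyst exchanges onto one of the two terminal alkenes, the new alkylidene adds across the other alkene of the same molecule to give a metallacyclobutane, and cycloreversion releases the chromene while ethene leaves as a gas and drives the reaction. The closest known reaction type is ring-closing metathesis of 2-vinylaryl 1,1-dimethylallyl ethers to 2,2-dimethyl-2H-chromenes. The one ring closed is the six-membered pyran, closed at C3=C4 by intramolecular metathesis of two monosubstituted alkenes held ortho to each other on ring B, so the ring alkene can only be cis. No stereocentre is formed. The step needs ring closure to win over oligomerisation and over two reactions of the tertiary allyl aryl ether: ionisation, and the aromatic Claisen shift toward C8, the ortho carbon that is still unsubstituted. High dilution, the gem-dimethyl group (which favours the folded conformer and makes the allyl alkene a poor cross-metathesis partner), acid-free solvent and a bath temperature of at most 40 °C should secure this, while the ketone, the methyl ethers and the two acetals are spectators.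

Step 10
Reactants: 14 [2,4-dimethoxy-6-(methoxymethoxy)phenyl][7-(methoxymethoxy)-2,2-dimethyl-2H-chromen-5-yl]methanone
Product: 15 (2-hydroxy-4,6-dimethoxyphenyl)(7-hydroxy-2,2-dimethyl-2H-chromen-5-yl)methanone
Conditions: HCl (1.25 M in MeOH), rt to 40 °C
Reagents that add atoms: none
Why: Acid-catalysed acetal exchange with methanol removes both MOM groups (the one ortho to the ketone first, helped by the carbonyl) under conditions commonly applied to 2,2-dimethyl-2H-chromenes; the aryl methyl ethers are stable, and the mild acid and temperature should spare the electron-rich chromene alkene.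

Compound list
1 | 5-bromobenzene-1,3-diol | Oc1cc(O)cc(Br)c1 | starting material
2 | [(2-bromo-4,6-dihydroxyphenyl)methylidene]dimethyliminium chloride | C[N+](C)=Cc1c(O)cc(O)cc1Br.[Cl-] | intermediate
3 | 2-bromo-4,6-dihydroxybenzaldehyde | O=Cc1c(O)cc(O)cc1Br | intermediate
4 | 2-bromo-6-hydroxy-4-(methoxymethoxy)benzaldehyde | O=Cc1c(O)cc(OCOC)cc1Br | intermediate
5 | 3-chloro-3-methylbut-1-yne | CC(C)(Cl)C#C | starting material
6 | 2-bromo-4-(methoxymethoxy)-6-[(2-methylbut-3-yn-2-yl)oxy]benzaldehyde | O=Cc1c(OC(C)(C)C#C)cc(OCOC)cc1Br | intermediate
7 | 2-bromo-4-(methoxymethoxy)-6-[(2-methylbut-3-en-2-yl)oxy]benzaldehyde | O=Cc1c(OC(C)(C)C=C)cc(OCOC)cc1Br | intermediate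
8 | 1-bromo-2-ethenyl-5-(methoxymethoxy)-3-[(2-methylbut-3-en-2-yl)oxy]benzene | C=Cc1c(OC(C)(C)C=C)cc(OCOC)cc1Br | intermediate
9 | 2-hydroxy-4,6-dimethoxybenzaldehyde | COc1cc(O)c(C=O)c(OC)c1 | starting material
10 | 2,4-dimethoxy-6-(methoxymethoxy)benzaldehyde | COCOc1cc(OC)cc(OC)c1C=O | intermediate
11 | {2-ethenyl-5-(methoxymethoxy)-3-[(2-methylbut-3-en-2-yl)oxy]phenyl}lithium | [Li]c1cc(OCOC)cc(OC(C)(C)C=C)c1C=C | intermediate
12 | racemic [2,4-dimethoxy-6-(methoxymethoxy)phenyl]{2-ethenyl-5-(methoxymethoxy)-3-[(2-methylbut-3-en-2-yl)oxy]phenyl}methanol | COCOc1cc(OC)cc(OC)c1C(O)c1cc(OCOC)cc(OC(C)(C)C=C)c1C=C | intermediate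
13 | [2,4-dimethoxy-6-(methoxymethoxy)phenyl]{2-ethenyl-5-(methoxymethoxy)-3-[(2-methylbut-3-en-2-yl)oxy]phenyl}methanone | COCOc1cc(OC)cc(OC)c1C(=O)c1cc(OCOC)cc(OC(C)(C)C=C)c1C=C | intermediate
14 | [2,4-dimethoxy-6-(methoxymethoxy)phenyl][7-(methoxymethoxy)-2,2-dimethyl-2H-chromen-5-yl]methanone | COCOc1cc(OC)cc(OC)c1C(=O)c1cc(OCOC)cc2OC(C)(C)C=Cc12 | intermediate
15 | (2-hydroxy-4,6-dimethoxyphenyl)(7-hydroxy-2,2-dimethyl-2H-chromen-5-yl)methanone | COc1cc(O)c(C(=O)c2cc(O)cc3c2C=CC(C)(C)O3)c(OC)c1 | target

Total steps: 10. Longest linear sequence: 9 steps (steps 1 to 5 and 7 to 10) from 5-bromobenzene-1,3-diol 1; step 6 is a one-step side branch.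

Steps most likely to fail

Step 9. The alkylidene may form only slowly on the doubly ortho-substituted styrene and may be held back by coordination of the neighbouring ketone oxygen. Over a long reaction time the tertiary allyl ether may then shift to C8 or ionise. The fallback closes the pyran before the ketone is built, by oxa-6π electrocyclisation instead of metathesis, and sets out from 4. Addition of excess 2-methylprop-1-enylmagnesium bromide (THF, 0 °C) to the aldehyde should give racemic 3-bromo-2-(1-hydroxy-3-methylbut-2-en-1-yl)-5-(methoxymethoxy)phenol F1. Loss of water (pyridinium p-toluenesulfonate cat., toluene, 60 °C) through the ortho-quinone methide, followed by electrocyclisation, should give 5-bromo-7-(methoxymethoxy)-2,2-dimethyl-2H-chromene F2. Bromine–lithium exchange (n-BuLi, THF, −78 °C) and addition to 10 under the conditions of step 7 should give racemic [2,4-dimethoxy-6-(methoxymethoxy)phenyl][7-(methoxymethoxy)-2,2-dimethyl-2H-chromen-5-yl]methanol F3. Oxidation under the conditions of step 8 comes back to the route at 14.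

Step 3. Etherification of the hydrogen-bonded, ortho-substituted phenol may be slow, and the base may instead eliminate hydrogen chloride from the tertiary chloride. The fallback sets out from 4 and installs the tertiary allyl ether directly by Tsuji–Trost O-allylation with tert-butyl 2-methylbut-3-en-2-yl carbonate and Pd(PPh3)4 in THF at 0 °C. The phenoxide should attack the more substituted end of the dimethylallyl fragment, and the aryl bromide should not react at this temperature. This comes back to the route at 7 and bypasses 6 and the semihydrogenation.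

Step 1. The electrophile may attack between the two hydroxyls, or formylate oxygen without forming the carbon–carbon bond, and the bromine slows the ring. The fallback sets out from 1 and formylates the dimethyl ether instead. O-Methylation (MeI, K2CO3, acetone) should give 1-bromo-3,5-dimethoxybenzene F4. Vilsmeier–Haack formylation (POCl3, DMF, 90 °C), para to one methoxy group and ortho to the other, should give 2-bromo-4,6-dimethoxybenzaldehyde F5. Cleavage of both methyl ethers with BBr3 (CH2Cl2, −78 °C to rt) comes back to the route at 3.

Further compounds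
F1 | step 9 | racemic 3-bromo-2-(1-hydroxy-3-methylbut-2-en-1-yl)-5-(methoxymethoxy)phenol | CC(C)=CC(O)c1c(O)cc(OCOC)cc1Br
F2 | step 9 | 5-bromo-7-(methoxymethoxy)-2,2-dimethyl-2H-chromene | COCOc1cc(Br)c2C=CC(C)(C)Oc2c1
F3 | step 9 | racemic [2,4-dimethoxy-6-(methoxymethoxy)phenyl][7-(methoxymethoxy)-2,2-dimethyl-2H-chromen-5-yl]methanol | COCOc1cc(OC)cc(OC)c1C(O)c1cc(OCOC)cc2OC(C)(C)C=Cc12
F0 | step 3 | none | none
F4 | step 1 | 1-bromo-3,5-dimethoxybenzene | COc1cc(OC)cc(Br)c1
F5 | step 1 | 2-bromo-4,6-dimethoxybenzaldehyde | COc1cc(OC)c(C=O)c(Br)c1
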